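The route rests on cutting the O1–C2 bond of the dihydrofuran ring. C2 is benzylic to ring A (the syringyl ring) and para to its free 4-OH, so it can be flattened to a para-quinone methide. The phenol oxygen of ring B, the future O1, then closes the five-membered ring and sets C2 trans to the hydroxymethyl-bearing C3 in one operation, so only C3 must be made enantiopure beforehand. The cyclisation substrate is an open-chain 1,2-diarylpropane-1,3-diol with both phenols free and the C5 formyl group in place. It is reached by an Evans syn-aldol reaction between a ring B arylacetyl oxazolidinone and O-benzylsyringaldehyde, then hydride removal of the auxiliary.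

Key step: step 10

Remarks on the chemistry:
- Atom labels follow the 2,3-dihydrobenzofuran numbering (O1, C2, C3, C3a, C4–C7, C7a). Ring A is the 4-hydroxy-3,5-dimethoxyphenyl group on C2 and ring B is the benzo ring. The target is the trans (2S,3R) isomer.
- The route delivers the open-chain triol as its (1S,2R) isomer. The configuration at C1 is of no consequence, because C1 becomes planar in step 10 and either epimer leads to the same product.

Step 1
Reactants: 1 5-bromovanillin (3-bromo-4-hydroxy-5-methoxybenzaldehyde)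
Product: 2 4-(benzyloxy)-3-bromo-5-methoxybenzaldehyde
Conditions: BnBr, K2CO3, DMF, 60 °C
Reagents that add atoms: benzyl bromide, BrCc1ccccc1
Why: Williamson ether synthesis, in which the phenoxide formed by K2CO3 displaces bromide from benzyl bromide by SN2 while the aldehyde and the aryl bromide are inert.

Step 2
Reactants: 2 4-(benzyloxy)-3-bromo-5-methoxybenzaldehyde
Product: 3 2-[4-(benzyloxy)-3-bromo-5-methoxyphenyl]-1,3-dioxolane
Conditions: HOCH2CH2OH, p-TsOH·H2O (cat.), toluene, reflux, Dean–Stark; Et3N quench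
Reagents that add atoms: ethylene glycol, OCCO
Why: Acid-catalysed acetalisation driven by azeotropic removal of water masks the formyl group as a dioxolane that should withstand the organozinc, hydroxide, boron enolate and hydride reagents that follow.

Step 3
Reactants: 3 2-[4-(benzyloxy)-3-bromo-5-methoxyphenyl]-1,3-dioxolane
Product: 4 ethyl 2-[2-(benzyloxy)-5-(1,3-dioxolan-2-yl)-3-methoxyphenyl]acetate
Conditions: BrZnCH2CO2Et (commercial solution), Pd(dba)2 (2 mol %), XPhos (4 mol %), THF, rt → 50 °C
Reagents that add atoms: (2-ethoxy-2-oxoethyl)zinc bromide, CCOC(=O)C[Zn]Br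
Why: Negishi-type cross-coupling of a Reformatsky reagent (palladium-catalysed α-arylation of a zinc ester enolate) by oxidative addition of the aryl bromide to zerovalent palladium, transmetalation from zinc and reductive elimination, with the bulky biaryl phosphine handling the ortho-alkoxy group and the weakly basic zinc enolate leaving the acetal and benzyl ether alone.

Step 4
Reactants: 4 ethyl 2-[2-(benzyloxy)-5-(1,3-dioxolan-2-yl)-3-methoxyphenyl]acetate
Product: 5 2-[2-(benzyloxy)-5-(1,3-dioxolan-2-yl)-3-methoxyphenyl]acetic acid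
Conditions: LiOH·H2O, THF–H2O, rt; then 1 M HCl to pH 5, 0 °C, immediate extraction
Reagents that add atoms: lithium hydroxide, [Li+].[OH-]
Why: Ester saponification, to which the benzyl ether and dioxolane are stable, followed by cold acidification only to pH 5 so that the acid is freed without opening the acetal.

Step 5
Reactants: 5 2-[2-(benzyloxy)-5-(1,3-dioxolan-2-yl)-3-methoxyphenyl]acetic acid; 6 (S)-4-benzyl-2-oxazolidinone
Product: 8 (4S)-4-benzyl-3-{2-[2-(benzyloxy)-5-(1,3-dioxolan-2-yl)-3-methoxyphenyl]acetyl}-1,3-oxazolidin-2-one, via mixed pivalic anhydride 7 (not isolated)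
Conditions: t-BuCOCl, Et3N, THF, −20 °C; then LiCl, 6, −20 °C → rt
Reagents that add atoms: none
Why: N-acylation of the oxazolidinone through a mixed pivalic anhydride promoted by LiCl, in which the nucleophile attacks the less hindered arylacetyl carbonyl and no stereocentre is formed or disturbed.

Step 6
Reactants: 9 syringaldehyde (4-hydroxy-3,5-dimethoxybenzaldehyde)
Product: 10 4-(benzyloxy)-3,5-dimethoxybenzaldehyde
Conditions: BnBr, K2CO3, DMF, 60 °C
Reagents that add atoms: benzyl bromide, BrCc1ccccc1
Why: Williamson ether synthesis that caps the ring A phenol with the same hydrogenolysable group as ring B, so that both are removed together later.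

Step 7
Reactants: 8 (4S)-4-benzyl-3-{2-[2-(benzyloxy)-5-(1,3-dioxolan-2-yl)-3-methoxyphenyl]acetyl}-1,3-oxazolidin-2-one; 10 4-(benzyloxy)-3,5-dimethoxybenzaldehyde
Product: 13 (4S)-4-benzyl-3-[(2S,3S)-3-[4-(benzyloxy)-3,5-dimethoxyphenyl]-2-[2-(benzyloxy)-5-(1,3-dioxolan-2-yl)-3-methoxyphenyl]-3-hydroxypropanoyl]-1,3-oxazolidin-2-one, via dibutylboron Z-enolate 11 (not isolated), via dibutylboron aldolate 12 (not isolated)
Conditions: n-Bu2BOTf, i-Pr2NEt, CH2Cl2, −78 → 0 °C; 10, −78 → 0 °C; then pH 7 buffer (NaH2PO4/Na2HPO4), MeOH, 30% H2O2, 0 °C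
Reagents that add atoms: none
Why: Evans syn-aldol reaction, in which soft enolisation gives the Z-boron enolate and a chair Zimmerman–Traxler transition state with the auxiliary carbonyl turned away lets the (S)-benzyl group direct the aldehyde to one enolate face, fixing the aryl-bearing carbon as (2S) in the imide (the future C3 of the target), while the carbinol centre formed alongside is erased in step 10.

Step 8
Reactants: 13 (4S)-4-benzyl-3-[(2S,3S)-3-[4-(benzyloxy)-3,5-dimethoxyphenyl]-2-[2-(benzyloxy)-5-(1,3-dioxolan-2-yl)-3-methoxyphenyl]-3-hydroxypropanoyl]-1,3-oxazolidin-2-one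
Product: 14 (1S,2R)-1-[4-(benzyloxy)-3,5-dimethoxyphenyl]-2-[2-(benzyloxy)-5-(1,3-dioxolan-2-yl)-3-methoxyphenyl]propane-1,3-diol
Conditions: LiBH4, H2O (1 equiv), Et2O–THF, 0 °C; quench with water
Reagents that add atoms: none
Why: Reductive cleavage of the N-acyl oxazolidinone by LiBH4, with hydride delivered to the exocyclic carbonyl assisted by the neighbouring hydroxyl, should give the primary alcohol and release the auxiliary at 0 °C without epimerising the aryl-bearing centre, whose descriptor changes from S to R only because the CIP priorities change.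

Step 9
Reactants: 14 (1S,2R)-1-[4-(benzyloxy)-3,5-dimethoxyphenyl]-2-[2-(benzyloxy)-5-(1,3-dioxolan-2-yl)-3-methoxyphenyl]propane-1,3-diol
Product: 16 (1S,2R)-2-(5-formyl-2-hydroxy-3-methoxyphenyl)-1-(4-hydroxy-3,5-dimethoxyphenyl)propane-1,3-diol, via free diphenol dioxolane 15 (not isolated)
Conditions: H2 (1 atm), 10% Pd/C, EtOAc, rt; filter; then PPTS (0.2 equiv), acetone–H2O (10:1), rt
Reagents that add atoms: water, O
Why: Catalytic hydrogenolysis should cleave the two phenolic benzyl ethers well before the benzylic C1–OH bond or the aryl dioxolane in neutral ethyl acetate, and the dioxolane, now para to a free phenol, should then hydrolyse under a pyridinium acid far too weak to ionise the C1 carbinol at a useful rate, so the open triol aldehyde can be isolated (any material that cyclises early is simply the product of step 10).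

Step 10
Reactants: 16 (1S,2R)-2-(5-formyl-2-hydroxy-3-methoxyphenyl)-1-(4-hydroxy-3,5-dimethoxyphenyl)propane-1,3-diol
Product: 18 (2S,3R)-2-(4-hydroxy-3,5-dimethoxyphenyl)-3-(hydroxymethyl)-7-methoxy-2,3-dihydro-1-benzofuran-5-carbaldehyde, via ring A para-quinone methide 17 (not isolated)
Conditions: CSA (0.2 equiv), MeCN (2% H2O), 0.02 M, rt → 40 °C
Reagents that add atoms: none
Why: The acid protonates the C1 hydroxyl, which is benzylic and para to the free 4-OH of ring A, and water leaves to give para-quinone methide 17 in which the former C1 (future C2) is planar; the ortho phenol oxygen of ring B then adds to this exocyclic methide carbon, forming O1–C2 as ring A rearomatises. The closest known reaction type is the acid-mediated cyclodehydration of 1,2-diarylpropane-1,3-diols to trans-2-aryl-3-(hydroxymethyl)dihydrobenzofurans, an intramolecular oxa-1,6-conjugate (vinylogous oxa-Michael) addition to a quinone methide. The dihydrofuran ring closes in the 5-exo-trig mode, since the attacked C=C bond lies outside the ring being formed. The new C2 centre is controlled by the existing C3 centre alone: the C1 configuration of 16 is erased, the oxygen adds anti to the hydroxymethyl group, and because the benzylic ether can reopen to 17 under the acid, the closure is reversible and should settle on the more stable trans (2S,3R) ring. The step needs chemoselectivity for the phenol over the primary hydroxyl and water, and it must not lose the C3 proton: attack by the primary hydroxyl would demand a four-membered oxetane, water only regenerates 16, and fast intramolecular capture at low acid strength, high dilution and mild temperature should outrun tautomerisation of 17 to a styrene or retro-Prins loss of formaldehyde, while the trace of water suppresses acetal formation at the formyl group.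

Step 11
Reactants: 18 (2S,3R)-2-(4-hydroxy-3,5-dimethoxyphenyl)-3-(hydroxymethyl)-7-methoxy-2,3-dihydro-1-benzofuran-5-carbaldehyde
Product: 19 methyl (2E)-3-[(2S,3R)-2-(4-hydroxy-3,5-dimethoxyphenyl)-3-(hydroxymethyl)-7-methoxy-2,3-dihydro-1-benzofuran-5-yl]prop-2-enoate
Conditions: Ph3P=CHCO2Me, THF, rt → 40 °C
Reagents that add atoms: methyl (triphenylphosphoranylidene)acetate, COC(=O)C=P(c1ccccc1)(c1ccccc1)c1ccccc1
Why: Wittig olefination with a stabilised ylide, which reacts only at the aldehyde, tolerates the hindered ring A phenol and the primary alcohol, and should give the E-enoate.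

Step 12
Reactants: 19 methyl (2E)-3-[(2S,3R)-2-(4-hydroxy-3,5-dimethoxyphenyl)-3-(hydroxymethyl)-7-methoxy-2,3-dihydro-1-benzofuran-5-yl]prop-2-enoate
Product: 20 4-[(2S,3R)-3-(hydroxymethyl)-5-[(1E)-3-hydroxyprop-1-en-1-yl]-7-methoxy-2,3-dihydro-1-benzofuran-2-yl]-2,6-dimethoxyphenol (target)
Conditions: i-Bu2AlH (6 equiv), THF–toluene, −78 → −20 °C; aq. potassium sodium tartrate
Reagents that add atoms: none
Why: DIBAL-H 1,2-reduction of the α,β-unsaturated ester to the allylic alcohol, with excess hydride covering the two acidic OH groups, low temperature keeping the alkene geometry and the benzylic aryl ether intact, and a tartrate work-up avoiding acid.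

Compound list
1 | 5-bromovanillin | COc1cc(C=O)cc(Br)c1O | starting material
2 | 4-(benzyloxy)-3-bromo-5-methoxybenzaldehyde | COc1cc(C=O)cc(Br)c1OCc1ccccc1 | intermediate
3 | 2-[4-(benzyloxy)-3-bromo-5-methoxyphenyl]-1,3-dioxolane | COc1cc(C2OCCO2)cc(Br)c1OCc1ccccc1 | intermediate
4 | ethyl 2-[2-(benzyloxy)-5-(1,3-dioxolan-2-yl)-3-methoxyphenyl]acetate | CCOC(=O)Cc1cc(C2OCCO2)cc(OC)c1OCc1ccccc1 | intermediate
5 | 2-[2-(benzyloxy)-5-(1,3-dioxolan-2-yl)-3-methoxyphenyl]acetic acid | OC(=O)Cc1cc(C2OCCO2)cc(OC)c1OCc1ccccc1 | intermediate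
6 | (S)-4-benzyl-2-oxazolidinone | O=C1N[C@@H](Cc2ccccc2)CO1 | starting material
7 | 2-[2-(benzyloxy)-5-(1,3-dioxolan-2-yl)-3-methoxyphenyl]acetic pivalic anhydride (not isolated) | CC(C)(C)C(=O)OC(=O)Cc1cc(C2OCCO2)cc(OC)c1OCc1ccccc1 | intermediate
8 | (4S)-4-benzyl-3-{2-[2-(benzyloxy)-5-(1,3-dioxolan-2-yl)-3-methoxyphenyl]acetyl}-1,3-oxazolidin-2-one | O=C(Cc1cc(C2OCCO2)cc(OC)c1OCc1ccccc1)N1[C@@H](Cc2ccccc2)COC1=O | intermediate
9 | syringaldehyde | COc1cc(C=O)cc(OC)c1O | starting material
10 | 4-(benzyloxy)-3,5-dimethoxybenzaldehyde | COc1cc(C=O)cc(OC)c1OCc1ccccc1 | intermediate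
11 | di-n-butylboron Z-enolate of 8 (not isolated) | CCCCB(CCCC)O/C(=C\c1cc(C2OCCO2)cc(OC)c1OCc1ccccc1)N1[C@@H](Cc2ccccc2)COC1=O | intermediate
12 | O-(di-n-butylboryl) aldolate of 13 (not isolated) | O=C(N1[C@@H](Cc2ccccc2)COC1=O)[C@@H](c1cc(C2OCCO2)cc(OC)c1OCc1ccccc1)[C@H](OB(CCCC)CCCC)c1cc(OC)c(OCc2ccccc2)c(OC)c1 | intermediate
13 | (4S)-4-benzyl-3-[(2S,3S)-3-[4-(benzyloxy)-3,5-dimethoxyphenyl]-2-[2-(benzyloxy)-5-(1,3-dioxolan-2-yl)-3-methoxyphenyl]-3-hydroxypropanoyl]-1,3-oxazolidin-2-one | O=C(N1[C@@H](Cc2ccccc2)COC1=O)[C@@H](c1cc(C2OCCO2)cc(OC)c1OCc1ccccc1)[C@H](O)c1cc(OC)c(OCc2ccccc2)c(OC)c1 | intermediate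
14 | (1S,2R)-1-[4-(benzyloxy)-3,5-dimethoxyphenyl]-2-[2-(benzyloxy)-5-(1,3-dioxolan-2-yl)-3-methoxyphenyl]propane-1,3-diol | OC[C@@H](c1cc(C2OCCO2)cc(OC)c1OCc1ccccc1)[C@H](O)c1cc(OC)c(OCc2ccccc2)c(OC)c1 | intermediate
15 | (1S,2R)-2-[5-(1,3-dioxolan-2-yl)-2-hydroxy-3-methoxyphenyl]-1-(4-hydroxy-3,5-dimethoxyphenyl)propane-1,3-diol (not isolated) | OC[C@@H](c1cc(C2OCCO2)cc(OC)c1O)[C@H](O)c1cc(OC)c(O)c(OC)c1 | intermediate
16 | (1S,2R)-2-(5-formyl-2-hydroxy-3-methoxyphenyl)-1-(4-hydroxy-3,5-dimethoxyphenyl)propane-1,3-diol | OC[C@@H](c1cc(C=O)cc(OC)c1O)[C@H](O)c1cc(OC)c(O)c(OC)c1 | intermediate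
17 | 4-[(2R)-2-(5-formyl-2-hydroxy-3-methoxyphenyl)-3-hydroxypropylidene]-2,6-dimethoxycyclohexa-2,5-dien-1-one (not isolated) | OC[C@@H](c1cc(C=O)cc(OC)c1O)C=C1C=C(OC)C(=O)C(OC)=C1 | intermediate
18 | (2S,3R)-2-(4-hydroxy-3,5-dimethoxyphenyl)-3-(hydroxymethyl)-7-methoxy-2,3-dihydro-1-benzofuran-5-carbaldehyde | COc1cc([C@H]2Oc3c(OC)cc(C=O)cc3[C@@H]2CO)cc(OC)c1O | intermediate
19 | methyl (2E)-3-[(2S,3R)-2-(4-hydroxy-3,5-dimethoxyphenyl)-3-(hydroxymethyl)-7-methoxy-2,3-dihydro-1-benzofuran-5-yl]prop-2-enoate | COc1cc([C@H]2Oc3c(OC)cc(/C=C/C(=O)OC)cc3[C@@H]2CO)cc(OC)c1O | intermediate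
20 | 4-[(2S,3R)-3-(hydroxymethyl)-5-[(1E)-3-hydroxyprop-1-en-1-yl]-7-methoxy-2,3-dihydro-1-benzofuran-2-yl]-2,6-dimethoxyphenol | COc1cc([C@H]2Oc3c(OC)cc(/C=C/CO)cc3[C@@H]2CO)cc(OC)c1O | target

Total step count: 12.
Longest linear sequence: 11 steps (steps 1–5 and 7–12, from 5-bromovanillin); step 6 is a one-step side branch.

Steps most likely to fail

Step 7. What may go wrong: the hindered, aryl-conjugated boron enolate may add only sluggishly to the electron-rich aldehyde, and on long reaction times retro-aldol cleavage or erosion of the configuration next to the imide may occur. The fallback sets C3 by enolate alkylation and forms the C1–C2 bond by aryl-metal addition. It sets out from 8. The sodium enolate (NaN(SiMe3)2, THF, −78 °C) is alkylated with benzyl chloromethyl ether on the face away from the auxiliary benzyl group (Evans alkylation) to give the (2R)-benzyloxymethylated imide F1. LiBH4 then releases the (2S)-3-(benzyloxy)-2-arylpropan-1-ol F2. Dess–Martin oxidation buffered with NaHCO3 gives the configurationally labile (2R)-3-(benzyloxy)-2-arylpropanal F3, which is used at once. In parallel, 4-bromo-2,6-dimethoxyphenol is benzylated (BnBr, K2CO3) to 2-(benzyloxy)-5-bromo-1,3-dimethoxybenzene F4, and Mg in THF converts this into [4-(benzyloxy)-3,5-dimethoxyphenyl]magnesium bromide F5. Addition of F5 to F3 at −78 °C should give the (2R)-tri-O-benzyl 1,2-diarylpropan-1-ol F6 as a mixture of C1 epimers, which is harmless. Treating F6 under the conditions of step 9, with a longer hydrogenolysis for the third, aliphatic benzyl ether, comes back to the route at 16.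

Step 9. What may go wrong: over-reduction during hydrogenolysis (loss of the benzylic C1 hydroxyl or reductive opening of the aryl dioxolane), or ring closure setting in while the formyl group is unmasked, so that 16 is not obtained cleanly. The fallback inverts the order, so that the aldehyde is released while both phenols are still capped and no ring can close. It sets out from 14. PPTS in wet acetone (rt → 40 °C) gives the bis(benzyl ether) formyl diol F7. The two benzyl ethers are then removed by catalytic transfer hydrogenolysis (10% Pd/C, 1,4-cyclohexadiene, EtOH, rt). This hydrogen-poor regime should spare the para-oxygenated aryl aldehyde and the benzylic alcohol, and it comes back to the route at 16.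

Step 10. What may go wrong: the quinone methide may lose the C3 proton (tautomerisation to a styrene, which would also destroy the C3 centre), formaldehyde may be lost by retro-Prins fragmentation under acid, or the formyl group and the diol may oligomerise through acetals. The fallback generates the same quinone methide without acid. It sets out from 16. Me3SiBr (CH2Cl2, 0 °C) converts the para-hydroxybenzylic alcohol into the benzylic bromide F8; silyl groups picked up in passing on oxygen are lost in the next stage. Shaking the solution with aqueous NaHCO3 then removes HBr in a 1,6-sense to give 17 at room temperature. The ring B phenoxide, which is fairly acidic because it is para to the formyl group, should close the ring anti to the hydroxymethyl group and come back to the route at 18.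

Further compounds
F1 | step 7 | (4S)-4-benzyl-3-[(2R)-3-(benzyloxy)-2-[2-(benzyloxy)-5-(1,3-dioxolan-2-yl)-3-methoxyphenyl]propanoyl]-1,3-oxazolidin-2-one | O=C(N1[C@@H](Cc2ccccc2)COC1=O)[C@@H](COCc1ccccc1)c1cc(C2OCCO2)cc(OC)c1OCc1ccccc1
F2 | step 7 | (2S)-3-(benzyloxy)-2-[2-(benzyloxy)-5-(1,3-dioxolan-2-yl)-3-methoxyphenyl]propan-1-ol | OC[C@@H](COCc1ccccc1)c1cc(C2OCCO2)cc(OC)c1OCc1ccccc1
F3 | step 7 | (2R)-3-(benzyloxy)-2-[2-(benzyloxy)-5-(1,3-dioxolan-2-yl)-3-methoxyphenyl]propanal | O=C[C@@H](COCc1ccccc1)c1cc(C2OCCO2)cc(OC)c1OCc1ccccc1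
F4 | step 7 | 2-(benzyloxy)-5-bromo-1,3-dimethoxybenzene | COc1cc(Br)cc(OC)c1OCc1ccccc1
F5 | step 7 | [4-(benzyloxy)-3,5-dimethoxyphenyl]magnesium bromide | COc1cc([Mg]Br)cc(OC)c1OCc1ccccc1
F6 | step 7 | (2R)-3-(benzyloxy)-1-[4-(benzyloxy)-3,5-dimethoxyphenyl]-2-[2-(benzyloxy)-5-(1,3-dioxolan-2-yl)-3-methoxyphenyl]propan-1-ol, both C1 epimers | OC(c1cc(OC)c(OCc2ccccc2)c(OC)c1)[C@@H](COCc1ccccc1)c1cc(C2OCCO2)cc(OC)c1OCc1ccccc1
F7 | step 9 | (1S,2R)-1-[4-(benzyloxy)-3,5-dimethoxyphenyl]-2-[2-(benzyloxy)-5-formyl-3-methoxyphenyl]propane-1,3-diol | OC[C@@H](c1cc(C=O)cc(OC)c1OCc1ccccc1)[C@H](O)c1cc(OC)c(OCc2ccccc2)c(OC)c1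
F8 | step 10 | (2R)-3-bromo-2-(5-formyl-2-hydroxy-3-methoxyphenyl)-3-(4-hydroxy-3,5-dimethoxyphenyl)propan-1-ol | OC[C@@H](c1cc(C=O)cc(OC)c1O)C(Br)c1cc(OC)c(O)c(OC)c1
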